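A direct plan would attach ring B to a finished chromone: 5,7-bis(tert-butyldimethylsilyloxy)chromone A1 would be coupled at C2, by an enantioselective nickel-catalysed reductive conjugate arylation, with an aryl bromide made from 4-bromo-2-geranylphenol A2 (itself from a phenoxide C-geranylation) by silylation to A3 and hydration of its distal alkene. Its weakest steps would be:
- the asymmetric reductive arylation, which would have to set the only stereocentre by a coupling known only in racemic form on simple enones;
- the hydration of one of the two trisubstituted alkenes of A3, which would differ little towards hydrogen-atom transfer;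
- the C-geranylation giving A2, in which O-alkylation and double alkylation would compete.

The new route disconnects ring C across both O1–C2 and C3–C4. The formyl phenol of ring A, which is the stable tautomer of a hydroxy-substituted ortho-quinone methide, and the 4-hydroxystyrene of ring B are annulated under a chiral phosphoric acid. This single operation joins the two arenes, closes ring C, brings in the C4 oxygen and sets C2; it exploits the free 4′-hydroxyl para to C2, which turns the vinyl group into a vinylogous enol. No C2–aryl coupling is needed, and the side chain is built from an alkynol by carboalumination and benzylic coupling, so neither phenoxide C-alkylation nor selective alkene hydration occurs.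

Key step: step 7

Assumption: the phosphoric acid is used as the enantiomer that delivers the (2S) series.

Step 1
Reactants: 1 2,4,6-trihydroxybenzaldehyde
Product: 2 2-hydroxy-4,6-bis(tert-butyldimethylsilyloxy)benzaldehyde
Conditions: TBSCl (2.1 equiv), imidazole (4.5 equiv), DMF, 0 °C
Reagents that add atoms: tert-butyldimethylsilyl chloride, CC(C)(C)[Si](C)(C)Cl
Why: Imidazole-mediated phenol silylation should take the para-hydroxyl and one of the two equivalent ortho-hydroxyls, while the last ortho-hydroxyl is held in the chelate hydrogen bond to the formyl group and stays free.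

Step 2
Reactants: 3 methyl hex-5-ynoate
Product: 4 2-methylhept-6-yn-2-ol
Conditions: MeMgBr (3.3 equiv), THF, 0 °C → rt; aq. NH4Cl
Reagents that add atoms: methylmagnesium bromide, C[Mg]Br
Why: Double Grignard addition to the ester should give the tertiary alcohol directly (the third equivalent is taken up by the acetylenic C–H, which is restored on work-up), so the hydroxyl of the side chain is in place before any alkene exists.

Step 3
Reactants: 5 4-bromo-2-methylphenol
Product: 6 (4-bromo-2-methylphenoxy)(tert-butyl)dimethylsilane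
Conditions: TBSCl (1.1 equiv), imidazole (2.2 equiv), DMF, rt
Reagents that add atoms: tert-butyldimethylsilyl chloride, CC(C)(C)[Si](C)(C)Cl
Why: Standard imidazole-mediated silyl ether formation blocks the phenol for the radical bromination and the organoaluminium chemistry that follow.

Step 4
Reactants: 6 (4-bromo-2-methylphenoxy)(tert-butyl)dimethylsilane
Product: 7 [4-bromo-2-(bromomethyl)phenoxy](tert-butyl)dimethylsilane
Conditions: NBS (1.05 equiv), AIBN (5 mol%), PhCF3, 80 °C
Reagents that add atoms: N-bromosuccinimide, O=C1CCC(=O)N1Br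
Why: Wohl–Ziegler bromination by a radical chain at the only benzylic position, run in a non-polar solvent so that ionic ring bromination of the silyl ether stays slow.

Step 5
Reactants: 4 2-methylhept-6-yn-2-ol; 7 [4-bromo-2-(bromomethyl)phenoxy](tert-butyl)dimethylsilane
Product: 9 (6E)-8-[5-bromo-2-(tert-butyldimethylsilyloxy)phenyl]-2,6-dimethyloct-6-en-2-ol, via (E)-alkenyldimethylalane 8 (not isolated)
Conditions: 4 (1.2 equiv), Me3Al (3.6 equiv), Cp2ZrCl2 (0.3 equiv), CH2Cl2, 0 °C → rt; volatiles removed; then 7 (1.0 equiv), Pd(PPh3)4 (5 mol%), THF, rt; aq. potassium sodium tartrate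
Reagents that add atoms: trimethylaluminium, C[Al](C)C
Why: Negishi zirconium-catalysed carboalumination adds methyl and aluminium syn across the terminal alkyne with methyl at the internal carbon (the hydroxyl riding as its aluminium alkoxide), and the Negishi cross-coupling of the E-alkenylalane with the benzylic bromide goes with retention, zerovalent palladium inserting into the benzylic C–Br bond far faster than into the electron-rich aryl C–Br bond at rt, so the E-trisubstituted alkene is fixed.

Step 6
Reactants: 9 (6E)-8-[5-bromo-2-(tert-butyldimethylsilyloxy)phenyl]-2,6-dimethyloct-6-en-2-ol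
Product: 11 4-ethenyl-2-[(2E)-7-hydroxy-3,7-dimethyloct-2-en-1-yl]phenol, via vinylarene silyl ether 10 (not isolated)
Conditions: CH2=CHBpin (1.5 equiv), PdCl2(dppf) (3 mol%), K2CO3 (3 equiv), 1,4-dioxane–H2O (5:1), 80 °C; then MeOH, rt → 40 °C; BHT (trace) on concentration, used at once
Reagents that add atoms: 2-ethenyl-4,4,5,5-tetramethyl-1,3,2-dioxaborolane, C=CB1OC(C)(C)C(C)(C)O1
Why: Suzuki–Miyaura vinylation of the aryl bromide, followed in the same flask by carbonate-mediated methanolysis of the aryl silyl ether, should free the 4-hydroxystyrene that the key step needs, the tertiary alcohol and the trisubstituted alkene being inert to both.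

Step 7
Reactants: 2 2-hydroxy-4,6-bis(tert-butyldimethylsilyloxy)benzaldehyde; 11 4-ethenyl-2-[(2E)-7-hydroxy-3,7-dimethyloct-2-en-1-yl]phenol
Product: 13 (2S,4S)-5,7-bis(tert-butyldimethylsilyloxy)-2-{4-hydroxy-3-[(2E)-7-hydroxy-3,7-dimethyloct-2-en-1-yl]phenyl}-3,4-dihydro-2H-chromen-4-ol, via para-quinone methide 12 (not isolated)
Conditions: 3,3′-bis(2,4,6-triisopropylphenyl)-1,1′-binaphthyl-2,2′-diyl hydrogen phosphate (10 mol%) of the required handedness, 11 (1.3 equiv, slow addition), 4 Å MS, toluene, −20 → 0 °C; Et3N quench
Reagents that add atoms: none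
Why: Proposed new method: a chiral phosphoric acid should catalyse a formal oxa-[4+2] annulation in which its acidic proton activates the formyl group of 2 (the conjugate acid is the hydroxy-substituted ortho-quinone methide cation of ring A) and its phosphoryl oxygen holds the phenol of 11, so that the vinylogous enol carbon of 11 adds to C4 and the resulting para-quinone methide 12 is captured at C2 by the free ortho-hydroxyl of ring A. The closest known reaction types are the chiral phosphoric acid-catalysed [4+2] cycloaddition of ortho-quinone methides with hydroxystyrenes to chromans, the chiral Brønsted acid-catalysed Prins addition of styrenes to aldehydes, the intramolecular [4+2] reaction of salicylaldehyde-derived alkoxy ortho-quinone methides, and the phosphoric acid-catalysed 1,6-addition to para-quinone methides. Ring C is closed by a 6-exo-trig oxa-1,6-addition, the stepwise limit of an inverse-demand hetero-Diels–Alder reaction, so that C3–C4 and O1–C2 are formed in one operation. C4 is set by the catalyst in the C–C bond formation within the doubly hydrogen-bonded complex, and C2 is set in the closure of 12 on the catalyst and is tied to C4, because this closure is reversible under the acid and should drain the C2 epimers into the 2,4-cis isomer with both substituents pseudo-equatorial, which is 2S when C4 is S. The step needs the vinylphenol alkene to react in preference to the trisubstituted alkene of the side chain and to the ring carbons of the silylated ring A, which the para-hydroxyl (a vinylogous enol bound to the catalyst) and the bulk of the silyl ethers secure, and it needs a single free ortho-hydroxyl in 2, which step 1 provides. The C4 carbinol is a temporary stereocentre that is erased in step 8, so only the configuration at C2 has to be right.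

Step 8
Reactants: 13 (2S,4S)-5,7-bis(tert-butyldimethylsilyloxy)-2-{4-hydroxy-3-[(2E)-7-hydroxy-3,7-dimethyloct-2-en-1-yl]phenyl}-3,4-dihydro-2H-chromen-4-ol
Product: 14 (2S)-5,7-bis(tert-butyldimethylsilyloxy)-2-{4-hydroxy-3-[(2E)-7-hydroxy-3,7-dimethyloct-2-en-1-yl]phenyl}-2,3-dihydro-4H-chromen-4-one
Conditions: activated MnO2 (15 equiv), CH2Cl2, rt
Reagents that add atoms: none
Why: Heterogeneous MnO2 oxidation of a benzylic alcohol that is strongly activated by the trioxygenated ring A should give the ketone under neutral conditions that cannot open the C2–O1 bond, the tertiary alcohol, the phenol and the isolated alkene not being oxidised.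

Step 9
Reactants: 14 (2S)-5,7-bis(tert-butyldimethylsilyloxy)-2-{4-hydroxy-3-[(2E)-7-hydroxy-3,7-dimethyloct-2-en-1-yl]phenyl}-2,3-dihydro-4H-chromen-4-one
Product: 15 (2S)-5,7-dihydroxy-2-{4-hydroxy-3-[(2E)-7-hydroxy-3,7-dimethyloct-2-en-1-yl]phenyl}-2,3-dihydro-4H-chromen-4-one
Conditions: HF·pyridine (excess), pyridine, THF, 0 °C → rt
Reagents that add atoms: none
Why: Buffered, mildly acidic fluoride desilylation removes the two aryl silyl ethers without forming a phenoxide, so the base-induced ring opening that racemises 5-hydroxy- and 4′-hydroxyflavanones is avoided, and the dilution in pyridine spares the tertiary alcohol and the alkene.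

## Compound list

1 | 2,4,6-trihydroxybenzaldehyde | O=Cc1c(O)cc(O)cc1O | starting material
2 | 2-hydroxy-4,6-bis(tert-butyldimethylsilyloxy)benzaldehyde | O=Cc1c(O)cc(O[Si](C)(C)C(C)(C)C)cc1O[Si](C)(C)C(C)(C)C | intermediate
3 | methyl hex-5-ynoate | C#CCCCC(=O)OC | starting material
4 | 2-methylhept-6-yn-2-ol | C#CCCCC(C)(C)O | intermediate
5 | 4-bromo-2-methylphenol | Cc1cc(Br)ccc1O | starting material
6 | (4-bromo-2-methylphenoxy)(tert-butyl)dimethylsilane | Cc1cc(Br)ccc1O[Si](C)(C)C(C)(C)C | intermediate
7 | [4-bromo-2-(bromomethyl)phenoxy](tert-butyl)dimethylsilane | BrCc1cc(Br)ccc1O[Si](C)(C)C(C)(C)C | intermediate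
8 | dimethyl{(1E)-6-[(dimethylalumanyl)oxy]-2,6-dimethylhept-1-en-1-yl}alumane | C/C(=C\[Al](C)C)CCCC(C)(C)O[Al](C)C | intermediate
9 | (6E)-8-[5-bromo-2-(tert-butyldimethylsilyloxy)phenyl]-2,6-dimethyloct-6-en-2-ol | C/C(=C\Cc1cc(Br)ccc1O[Si](C)(C)C(C)(C)C)CCCC(C)(C)O | intermediate
10 | tert-butyl{4-ethenyl-2-[(2E)-7-hydroxy-3,7-dimethyloct-2-en-1-yl]phenoxy}dimethylsilane | C/C(=C\Cc1cc(C=C)ccc1O[Si](C)(C)C(C)(C)C)CCCC(C)(C)O | intermediate
11 | 4-ethenyl-2-[(2E)-7-hydroxy-3,7-dimethyloct-2-en-1-yl]phenol | C/C(=C\Cc1cc(C=C)ccc1O)CCCC(C)(C)O | intermediate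
12 | 4-{(3S)-3-[2-hydroxy-4,6-bis(tert-butyldimethylsilyloxy)phenyl]-3-hydroxypropylidene}-2-[(2E)-7-hydroxy-3,7-dimethyloct-2-en-1-yl]cyclohexa-2,5-dien-1-one (geometry of the exocyclic alkene not defined) | C/C(=C\CC1=CC(=CC[C@H](O)c2c(O)cc(O[Si](C)(C)C(C)(C)C)cc2O[Si](C)(C)C(C)(C)C)C=CC1=O)CCCC(C)(C)O | intermediate
13 | (2S,4S)-5,7-bis(tert-butyldimethylsilyloxy)-2-{4-hydroxy-3-[(2E)-7-hydroxy-3,7-dimethyloct-2-en-1-yl]phenyl}-3,4-dihydro-2H-chromen-4-ol | C/C(=C\Cc1cc([C@@H]2C[C@H](O)c3c(O[Si](C)(C)C(C)(C)C)cc(O[Si](C)(C)C(C)(C)C)cc3O2)ccc1O)CCCC(C)(C)O | intermediate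
14 | (2S)-5,7-bis(tert-butyldimethylsilyloxy)-2-{4-hydroxy-3-[(2E)-7-hydroxy-3,7-dimethyloct-2-en-1-yl]phenyl}-2,3-dihydro-4H-chromen-4-one | C/C(=C\Cc1cc([C@@H]2CC(=O)c3c(O[Si](C)(C)C(C)(C)C)cc(O[Si](C)(C)C(C)(C)C)cc3O2)ccc1O)CCCC(C)(C)O | intermediate
15 | (2S)-5,7-dihydroxy-2-{4-hydroxy-3-[(2E)-7-hydroxy-3,7-dimethyloct-2-en-1-yl]phenyl}-2,3-dihydro-4H-chromen-4-one | C/C(=C\Cc1cc([C@@H]2CC(=O)c3c(O)cc(O)cc3O2)ccc1O)CCCC(C)(C)O | target

Total step count: 9. Longest linear sequence: 7 steps (steps 3 to 9).

Steps most likely to fail: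

Step 7 (the proposed new method). The facial discrimination in the C–C bond formation may be insufficient, or it may be eroded by reversible ring opening through 12; acid-induced self-oligomerisation of the vinylphenol may also lower the conversion. The fallback uses known chemistry and secures the configuration after the event. Whatever enantiomeric purity step 7 delivers, the material would be carried through step 8, and the scalemic ketone 14 would be upgraded by kinetic resolution through asymmetric transfer hydrogenation with RuCl(p-cymene)[(R,R)-N-tosyl-1,2-diphenylethylenediamine] and HCO2H–Et3N (5:2) at rt. By the usual sense of this catalyst with aryl ketones, the (2R)-ketone should be reduced to the cis-flavanol (2R,4R)-5,7-bis(tert-butyldimethylsilyloxy)-2-{4-hydroxy-3-[(2E)-7-hydroxy-3,7-dimethyloct-2-en-1-yl]phenyl}-3,4-dihydro-2H-chromen-4-ol F1, which would be removed by chromatography, while the (2S)-ketone is left. The fallback sets out from 14 and comes back at 14.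

Step 5. In the one-pot sequence a methyl group may be transferred instead of the alkenyl group, the alkenylalane may be protonated before it couples, or the aryl bromide may take part in the coupling. The fallback separates the two events and inverts the polarity. Alane 8, made from 4 as in step 5, would be quenched with I2 in THF at −30 °C to give (6E)-7-iodo-2,6-dimethylhept-6-en-2-ol F2. Bromide 7 would be converted with zinc dust and LiCl in THF into {[5-bromo-2-(tert-butyldimethylsilyloxy)phenyl]methyl}zinc bromide F3. F2 and an excess of F3 would then be joined by a Negishi coupling with Pd(PPh3)4 at rt. The fallback sets out from 4 and 7 and comes back at 9.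

Step 8. The free para-alkylphenol may be oxidised, or the electron-rich C4 carbinol may ionise on the oxide surface and eliminate, instead of being oxidised cleanly. The fallback masks the phenol so that a homogeneous oxidant can be used. TBSCl and imidazole (DMF, 0 °C) should silylate the phenol of 13 in preference to the hindered secondary and tertiary alcohols, giving (2S,4S)-5,7-bis(tert-butyldimethylsilyloxy)-2-{4-(tert-butyldimethylsilyloxy)-3-[(2E)-7-hydroxy-3,7-dimethyloct-2-en-1-yl]phenyl}-3,4-dihydro-2H-chromen-4-ol F4. Dess–Martin periodinane with NaHCO3 in CH2Cl2 would give (2S)-5,7-bis(tert-butyldimethylsilyloxy)-2-{4-(tert-butyldimethylsilyloxy)-3-[(2E)-7-hydroxy-3,7-dimethyloct-2-en-1-yl]phenyl}-2,3-dihydro-4H-chromen-4-one F5, and the conditions of step 9 would remove all three silyl groups. The fallback sets out from 13 and comes back at 15.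

## Further compounds

F1 | step 7 | (2R,4R)-5,7-bis(tert-butyldimethylsilyloxy)-2-{4-hydroxy-3-[(2E)-7-hydroxy-3,7-dimethyloct-2-en-1-yl]phenyl}-3,4-dihydro-2H-chromen-4-ol | C/C(=C\Cc1cc([C@H]2C[C@@H](O)c3c(O[Si](C)(C)C(C)(C)C)cc(O[Si](C)(C)C(C)(C)C)cc3O2)ccc1O)CCCC(C)(C)O
F2 | step 5 | (6E)-7-iodo-2,6-dimethylhept-6-en-2-ol | C/C(=C\I)CCCC(C)(C)O
F3 | step 5 | {[5-bromo-2-(tert-butyldimethylsilyloxy)phenyl]methyl}zinc bromide | Br[Zn]Cc1cc(Br)ccc1O[Si](C)(C)C(C)(C)C
F4 | step 8 | (2S,4S)-5,7-bis(tert-butyldimethylsilyloxy)-2-{4-(tert-butyldimethylsilyloxy)-3-[(2E)-7-hydroxy-3,7-dimethyloct-2-en-1-yl]phenyl}-3,4-dihydro-2H-chromen-4-ol | C/C(=C\Cc1cc([C@@H]2C[C@H](O)c3c(O[Si](C)(C)C(C)(C)C)cc(O[Si](C)(C)C(C)(C)C)cc3O2)ccc1O[Si](C)(C)C(C)(C)C)CCCC(C)(C)O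
F5 | step 8 | (2S)-5,7-bis(tert-butyldimethylsilyloxy)-2-{4-(tert-butyldimethylsilyloxy)-3-[(2E)-7-hydroxy-3,7-dimethyloct-2-en-1-yl]phenyl}-2,3-dihydro-4H-chromen-4-one | C/C(=C\Cc1cc([C@@H]2CC(=O)c3c(O[Si](C)(C)C(C)(C)C)cc(O[Si](C)(C)C(C)(C)C)cc3O2)ccc1O[Si](C)(C)C(C)(C)C)CCCC(C)(C)O
A1 | direct plan | 5,7-bis(tert-butyldimethylsilyloxy)-4H-chromen-4-one | O=c1ccoc2cc(O[Si](C)(C)C(C)(C)C)cc(O[Si](C)(C)C(C)(C)C)c12
A2 | direct plan | 4-bromo-2-[(2E)-3,7-dimethylocta-2,6-dien-1-yl]phenol | C/C(=C\Cc1cc(Br)ccc1O)CCC=C(C)C
A3 | direct plan | {4-bromo-2-[(2E)-3,7-dimethylocta-2,6-dien-1-yl]phenoxy}(tert-butyl)dimethylsilane | C/C(=C\Cc1cc(Br)ccc1O[Si](C)(C)C(C)(C)C)CCC=C(C)C
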